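## Analysis of the target

The target 30 is a trans-fused bicyclo[5.3.0]decene (a hydroazulene of the daucane type) that carries a 4-hydroxybenzoate. Numbering used throughout: seven-membered ring C1(Me)=C2–C3–C4(Me)–C8–C9(O-acyl)–C10, five-membered ring C4–C5(OH)–C6–C7(OH)(iPr)–C8. There are five stereocentres (4R,5R,7R,8S,9S): the quaternary C4 with its angular methyl, C8–H trans to that methyl, the C5 and C7 hydroxyls both on the methyl face, and the isopropyl group and the equatorial C9 acyloxy group on the face of H8. C9, C8, C4 and C5 are contiguous and C7 sits on C8, so every centre touches the ring fusion and must be set with reference to it. Sensitive points are the tertiary carbinol (dehydration), the two oxygens β to C7 (elimination and C8 epimerisation whenever C7 is a ketone), the aryl ester with its free phenol (base, acyl transfer) and the trisubstituted alkene. The difficulty lies in the trans fusion at a quaternary carbon, in placing the alkene at C1=C2 and nowhere else, and in telling three hydroxyls apart. The strategy rests on one feature: C7 is a latent ketone whose α-carbon C6 is a methylene lying 1,5 to the oxygen-bearing C5 through C7–C8–C4. In a monocyclic cycloheptene C5 is simply a CH2–O arm on the quaternary carbon, so the C5–C6 bond can be made last by insertion of a C6 carbenoid into a C5–H bond.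

## Retrosynthetic reasoning

**30 ⇒ 29 ⇒ 24 + 27.** The C9–O acyl bond is cut last, because an aryl ester at C9 would not survive organometallic addition at C7 and would be a good leaving group β to the C7 ketone. The acid is carried as its phenol silyl ether 27 (from 25), so that one fluoride step at the end frees the phenol and the C5 hydroxyl together. Forward, only the secondary C9 hydroxyl of 24 must be acylated in the presence of the tertiary C7 hydroxyl.

**24 ⇒ 23 ⇒ 22.** The C7–isopropyl bond is cut next, leading to ketone 22. The carbonyl is flanked on one face by the angular methyl and the C5 silyloxy group, so a nucleophile should enter from the H8 face and give the 7R carbinol. The two oxygens need silyl groups of different lability, a triethylsilyl ether on C9 and a tert-butyldimethylsilyl ether on C5, so that C9 can be freed alone.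

**22 ⇒ 21 (key disconnection).** The C5–C6 bond is cut, which opens the five-membered ring to the diazomethyl ketone 21. This bond is chosen because it is the only ring bond whose formation touches no existing stereocentre except the new C5. The fusion centres C4 and C8 and the C9 carbinol are already fixed in a monocyclic ring, where trans placement of two equatorial arms is easy. The forward reaction must insert into the oxygen-activated C5–H bond rather than into allylic C–H bonds or the alkene. A benzylic ether on C9 is avoided: its oxygen lies 1,5 to the carbenoid carbon and would trap it as a five-membered oxonium ylide that rearranges by benzyl shift.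

**21 ⇒ 19 ⇒ 16 ⇒ 15.** The C6–C7 bond is cut back to the acid 19 (acylation of a diazomethane equivalent). The acid and the C5 silyl ether of 19 are then folded back into the γ-lactone 16, and removal of the C9 silyl ether leads to the hydroxy lactone 15. In the lactone the C7 carbonyl and the C5 oxygen are tied together, so both carbons already hold the oxidation levels needed. The C9 oxygen is silylated while the lactone is still closed, so the later silylation at C5 meets no second free hydroxyl.

**15 ⇒ 12.** The C5 methylene is traced to an acetal carbon. In 12 this carbon carries the menthyloxy group that serves as the resolving and directing element. Forward, one hydrolysis–reduction removes it.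

**12 ⇒ 11.** The C1=C2 alkene is cut by ring-closing metathesis. No other disconnection places the trisubstituted alkene without regiochemical doubt. Forward, an allyl group on C4 and a methallyl group on C10 must close a seven-membered ring trans-fused to the lactone.

**11 ⇒ 7 + 9.** The C8–C9 bond is an aldol bond between the enolate of lactone 7 and the aldehyde 9 (made from 8). It is cut here because the lactone enolate has one accessible face (opposite the C4 allyl and C5 menthyloxy groups), which sets C8, and a ring-locked E geometry, which favours the anti relationship needed at C9.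

**7 ⇒ 5.** The C4–methyl bond is cut by conjugate addition to butenolide 5. The quaternary centre is made here, before any other stereocentre exists, under control of the neighbouring acetal carbon.

**5 ⇒ 3 + 4 and 3 ⇒ 1 + 2.** The acetal is cut to the hydroxybutenolide 3 and menthol 4. Then 3 is cut at its C=C bond to the two small aldehydes 1 and 2, which deliver C7–C8 and C5–C4–C3–C2 with the allyl group in place.

## Alternatives that were turned down

**Alternative 1: ring expansion of an arene by a diazoketone.** The disconnection cuts C4–C8 and C4–C3, so a benzene ring becomes the seven-membered ring. Forward, Rh2(OAc)4 (divalent rhodium) would generate a carbenoid at the methyl-bearing C4. This adds across an arene bond, and electrocyclic opening of the cyclopropane-fused intermediate would give the azulenone A1.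
- For it: both rings and the quaternary carbon arise in one step from a flat, cheap aromatic precursor. The only stereocentre needed beforehand is the C7 carbinol. On skeleton-building economy it is stronger than the chosen route.
- Against it: A1 is a cycloheptatriene with three ring double bonds where 30 has one. Two of them must be reduced selectively, and C8, C9 and C5 must be set afterwards on a bicyclic enol ether. Delivering hydrogen to C8 trans to the angular methyl is the less likely outcome there. A diazo carbon that carries an alkyl group also tends to undergo 1,2-hydride shift instead of arene addition. Control of C4 by the remote C7 centre is uncertain.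
- Comparison: the chosen strategy is longer in bond-forming steps, but the trans fusion is decided before the key step and a single new stereocentre is created in it.

**Alternative 2: (5+2) cycloaddition of a siloxyvinylcyclopropane.** The disconnection cuts C2–C3 and C1–C10. Forward, [Rh(CO)2Cl]2 (monovalent rhodium) would open the C8–C3 cyclopropane bond of a cyclopentane-bound vinylcyclopropane and insert propyne A3 to give the bicyclic silyl enol ether A2.
- For it: it is convergent, forms two C–C bonds and the seven-membered ring at once, and leaves C1=C2 where it belongs. The five-membered ring with C7 comes from the chiral pool.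
- Against it: the methyl group of A3 must end on C1 and not on C2, which is not assured for a small terminal alkyne. The fully substituted cyclopropane that carries the quaternary C4 must open at one specific bond. A2 still has a tetrasubstituted C8=C9 enol ether, so the trans ring-fusion hydrogen and the C9 carbinol would have to be set late by protonation and reduction, which tend to give the cis-fused system. Making the substituted vinylcyclopropane with C4, C5 and C7 defined is itself long.
- Comparison: the cycloaddition is more convergent. The chosen route instead fixes C8 and C9 early, in a monocyclic lactone where anti approach is dependable.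

**Alternative 3: transannular epoxide–olefin closure of a ten-membered ring.** The disconnection cuts C4–C8 across a cyclodecadiene epoxide. Forward, BF3·OEt2 or Sc(OTf)3 in wet CH2Cl2 would open the C4–C5 epoxide, the C7=C8 alkene would attack C4, and water would capture the C7 cation, giving A4, the phenol silyl ether of 30.
- For it: it is biomimetic and creates both rings and up to four stereocentres in one step with the ester already in place. Only a desilylation would remain, so after the macrocycle it is the shortest endgame of all.
- Against it: the outcome at C4, C5, C7 and C8 depends on the conformer population of a flexible medium ring. The C7 cation next to isopropyl can eliminate, undergo hydride shift or be captured by the neighbouring C9 ester carbonyl. The C1=C2 alkene can compete as the nucleophile. The stereodefined ten-membered epoxide with fixed alkene geometries is a harder target than any intermediate of the chosen route.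
- Comparison: the chosen strategy needs more steps, but each stereocentre has a nameable controlling element, and the one risky step forms a single bond.

Key step: step 11

Remark on the chemistry (assumption): the menthyl acetal 5 is assumed to behave like the unsubstituted 5-menthyloxyfuranone, whose acetal epimers interconvert under acid and separate by crystallisation. If it does not crystallise, the epimers are separated by chromatography. Locants such as C4, C8 and C9 in names refer to the skeleton numbering given in the analysis.

## Route

Step 1
Reactants: 1 glyoxylic acid (used as monohydrate); 2 pent-4-enal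
Product: 3 5-hydroxy-4-(prop-2-en-1-yl)furan-2(5H)-one (racemic hemiacetal)
Conditions: morpholine hydrochloride, dioxane/H2O, reflux
Reagents that add atoms: none
Why: Amine-salt mediated aldol-type condensation of the enolisable aldehyde with glyoxylic acid, dehydration and closure of the formyl acrylic acid to the cyclic pseudo acid, a known way to 4-alkyl-5-hydroxybutenolides; the weakly acidic medium should leave the skipped allyl alkene in place, and the hemiacetal centre is racemic and is fixed in step 2.

Step 2
Reactants: 3 5-hydroxy-4-(prop-2-en-1-yl)furan-2(5H)-one; 4 menthol, used as whichever enantiomer delivers 5 on crystallisation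
Product: 5 (5S)-5-menthyloxy-4-(prop-2-en-1-yl)furan-2(5H)-one
Conditions: 10-camphorsulfonic acid (cat.), toluene, reflux, Dean–Stark; crystallisation from hexane; mother liquor re-equilibrated with the same acid
Reagents that add atoms: none
Why: Acid-catalysed acetalisation of the cyclic hemiacetal; the two acetal epimers interconvert through the oxocarbenium ion, so the 5S epimer is collected by crystallisation and the rest recycled; this acetal carbon is the only source of absolute configuration in the route.

Step 3
Reactants: 5 (5S)-5-menthyloxy-4-(prop-2-en-1-yl)furan-2(5H)-one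
Product: 7 (4R,5S)-4-methyl-5-menthyloxy-4-(prop-2-en-1-yl)dihydrofuran-2(3H)-one, via silyl ketene acetal 6 (not isolated)
Conditions: Me2CuLi (from CuI and MeLi), Me3SiCl, THF/Et2O, −78 to −30 °C; aq. NH4Cl
Reagents that add atoms: lithium dimethylcuprate ([Li+].C[Cu-]C)
Why: Conjugate addition of a Gilman cuprate, accelerated by the silyl chloride, to the β-substituted butenolide; methyl is delivered to C4 anti to the adjacent menthyloxy group, which sets the quaternary centre as 4R with the allyl group on the menthyloxy face; the labile silyl ketene acetal is hydrolysed on work-up.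

Step 4
Reactants: 8 3-methylbut-3-en-1-ol
Product: 9 3-methylbut-3-enal
Conditions: Dess–Martin periodinane, NaHCO3, CH2Cl2, 0 °C; filtered solution used at once
Reagents that add atoms: none
Why: Buffered Dess–Martin oxidation of a primary homoallylic alcohol; the neutral, cold conditions avoid migration of the alkene into conjugation, and the aldehyde is not stored.

Step 5
Reactants: 7 (4R,5S)-4-methyl-5-menthyloxy-4-(prop-2-en-1-yl)dihydrofuran-2(3H)-one; 9 3-methylbut-3-enal
Product: 11 (3S,4R,5S)-3-[(1S)-1-hydroxy-3-methylbut-3-en-1-yl]-4-methyl-5-menthyloxy-4-(prop-2-en-1-yl)dihydrofuran-2(3H)-one, via lithium enolate 10 (not isolated)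
Conditions: LiN(iPr)2, THF, −78 °C; ZnCl2; then 9 in CH2Cl2, −78 °C; aq. NH4Cl
Reagents that add atoms: none
Why: Aldol addition of a ring-locked E enolate; the aldehyde reaches C8 from the face opposite both the C4 allyl group and the C5 menthyloxy group (8S), and the chair Zimmerman–Traxler transition state of an E enolate, like the chelated zinc aldolate at equilibrium, places the new hydroxyl anti to C4 (9S).

Step 6
Reactants: 11 aldol adduct
Product: 12 (3S,3aR,8S,8aS)-8-hydroxy-3a,6-dimethyl-3-menthyloxy-3,3a,4,7,8,8a-hexahydro-1H-cyclohepta[c]furan-1-one (trans-fused; skeleton 4R,5S,8S,9S)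
Conditions: second-generation Grubbs catalyst RuCl2(=CHPh)(PCy3)(H2IMes) (5 mol%), CH2Cl2 (5 mM), 40 °C
Reagents that add atoms: none
Why: Ring-closing metathesis of a monosubstituted with a 1,1-disubstituted alkene closes the seven-membered ring and fixes the trisubstituted alkene at C1=C2 without ambiguity; the two chains are trans on the lactone, so a trans-fused bicycle forms and no stereocentre changes.

Step 7
Reactants: 12 bicyclic lactone acetal
Product: 15 (3aR,8S,8aS)-8-hydroxy-3a,6-dimethyl-3,3a,4,7,8,8a-hexahydro-1H-cyclohepta[c]furan-1-one (skeleton 4R,8S,9S), via formyl acid 13 (not isolated), via dihydroxy acid 14 (not isolated)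
Conditions: KOH, NaBH4, EtOH/H2O, 0 °C to rt; then 2 M HCl to pH 2, rt
Reagents that add atoms: potassium hydroxide ([K+].[OH-])
Why: Hydroxide opens the pseudo ester and the hemiacetal collapses with loss of menthol to a non-enolisable neopentyl aldehyde, which NaBH4 reduces; acidification relactonises to the γ-lactone, so C5 reaches the alcohol level and C7 the acid level in one operation with no change at C4, C8 or C9.

Step 8
Reactants: 15 hydroxy lactone
Product: 16 (3aR,8S,8aS)-3a,6-dimethyl-8-[(triethylsilyl)oxy]-3,3a,4,7,8,8a-hexahydro-1H-cyclohepta[c]furan-1-one (skeleton 4R,8S,9S)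
Conditions: Et3SiOTf, 2,6-lutidine, CH2Cl2, −78 to 0 °C
Reagents that add atoms: triethylsilyl trifluoromethanesulfonate (CC[Si](CC)(CC)OS(=O)(=O)C(F)(F)F)
Why: Silyl triflate silylation of the hindered secondary hydroxyl while the lactone is still closed; capping C9 first blocks retro-aldol cleavage of C8–C9 in the basic step that follows and leaves the later C5 silylation with no competing hydroxyl. A triethylsilyl ether offers the later carbenoid no migrating group and can be removed in the presence of the C5 tert-butyldimethylsilyl ether.

Step 9
Reactants: 16 silyl-protected lactone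
Product: 19 (1S,2R,7S)-2-({[tert-butyl(dimethyl)silyl]oxy}methyl)-2,5-dimethyl-7-[(triethylsilyl)oxy]cyclohept-4-ene-1-carboxylic acid (skeleton 4R,8S,9S), via hydroxy acid lithium salt 17 (not isolated), via silyl ester 18 (not isolated)
Conditions: LiOH, THF/H2O, 0 °C to rt; evaporate, toluene azeotrope; tBuMe2SiCl, imidazole, DMF, rt; then K2CO3 (cat.), MeOH/THF/H2O, 0 °C; pH 5 phosphate buffer
Reagents that add atoms: lithium hydroxide ([Li+].[OH-]); tert-butyldimethylsilyl chloride (CC(C)(C)[Si](C)(C)Cl)
Why: Saponification of the γ-lactone to the lithium carboxylate, silylation of the carboxylate and of the freed primary hydroxyl without acidification in between (so the hydroxy acid cannot relactonise), then carbonate methanolysis of the labile silyl ester, a known three-stage way from a lactone to an O-silyl hydroxy acid. The secondary triethylsilyl ether should survive cold aqueous hydroxide and carbonate, and the pH 5 work-up spares it.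

Step 10
Reactants: 19 bis-silyl ether acid
Product: 21 2-diazo-1-[(1S,2R,7S)-2-({[tert-butyl(dimethyl)silyl]oxy}methyl)-2,5-dimethyl-7-[(triethylsilyl)oxy]cyclohept-4-en-1-yl]ethan-1-one (skeleton 4R,8S,9S), via acid chloride 20 (not isolated)
Conditions: 1-chloro-N,N,2-trimethylprop-1-en-1-amine, CH2Cl2, 0 °C; then Me3SiCHN2 (hexane, 3 equiv), MeCN/THF, 0 °C to rt
Reagents that add atoms: (trimethylsilyl)diazomethane (C[Si](C)(C)C=[N+]=[N-])
Why: Acid chloride formation under neutral conditions with an α-chloroenamine, then acylation of the silyl diazomethane (first stage of an Arndt–Eistert sequence) with loss of the silyl group as chloride; no amine base is present, so C8 is not epimerised through a ketene and the silyl ethers see no acid.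

Step 11
Reactants: 21 diazomethyl ketone
Product: 22 (3R,3aR,8S,8aS)-3-{[tert-butyl(dimethyl)silyl]oxy}-3a,6-dimethyl-8-[(triethylsilyl)oxy]-3,3a,4,7,8,8a-hexahydroazulen-1(2H)-one (trans-fused; skeleton 4R,5R,8S,9S)
Conditions: Rh2(OAc)4 (1 mol%), CH2Cl2, rt, slow addition of 21 (final 2 mM)
Reagents that add atoms: none
Why: Rh2(OAc)4 (divalent rhodium) extrudes N2 from 21 to give an electrophilic carbenoid at C6; the closest known reaction type is the 1,5 C–H insertion of α-diazo ketones next to ether oxygen, which gives 3-alkoxycyclopentanones. The carbenoid carbon and the C5 methylene are held 1,5 through C7–C8–C4, so a three-centre, hydride-transfer-like transition state forms C5–C6 and closes the cyclopentanone by C–C bond formation at the exocyclic CH2 of the C4 arm, the C5–H bonds being made hydridic by the silyloxy lone pairs. The acyl group on C8 and the silyloxymethyl arm on C4 are already trans and both equatorial on the cycloheptene, so the fusion can only be trans and no existing centre is touched. The one new stereocentre, C5, comes from the choice between two diastereotopic hydrogens: in the chair-like transition state the silyloxy group takes the pseudo-equatorial position, which is the one cis to the angular methyl (5R). The other 1,5 sites are C3–H and C10–H, which are allylic but lack oxygen activation and would give strained bridged bicyclo[4.2.1] ketones, and the primary C–H bonds of the C4 methyl. Transannular cyclopropanation of C1=C2 would need the acyl group axial over the ring, a conformer that also forces both oxygen-bearing arms axial. The C9 oxygen is a hindered, weakly basic triethylsilyl ether with no migrating group, so ylide formation there, which a benzylic ether would invite, has no productive exit. Slow addition at high dilution should suppress carbene dimerisation.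

Step 12
Reactants: 22 bicyclic ketone
Product: 23 (1R,3R,3aR,8S,8aS)-3-{[tert-butyl(dimethyl)silyl]oxy}-3a,6-dimethyl-1-(propan-2-yl)-8-[(triethylsilyl)oxy]-1,2,3,3a,4,7,8,8a-octahydroazulen-1-ol (skeleton 4R,5R,7R,8S,9S)
Conditions: iPrMgCl, anhydrous CeCl3, THF, −78 °C; aq. NH4Cl
Reagents that add atoms: isopropylmagnesium chloride (CC(C)[Mg]Cl)
Why: 1,2-Addition of an organocerium reagent, whose low basicity should avoid enolisation and β-elimination of either silyloxy group; the face cis to the angular methyl and the C5 silyloxy group is blocked, so isopropyl enters from the H8 face and gives the 7R carbinol.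

Step 13
Reactants: 23 tertiary alcohol
Product: 24 (1R,3R,3aR,8S,8aS)-3-{[tert-butyl(dimethyl)silyl]oxy}-3a,6-dimethyl-1-(propan-2-yl)-1,2,3,3a,4,7,8,8a-octahydroazulene-1,8-diol
Conditions: pyridinium p-toluenesulfonate (cat.), MeOH/CH2Cl2, 0 °C
Reagents that add atoms: none
Why: Acid-catalysed methanolysis cleaves a triethylsilyl ether far faster than the hindered secondary tert-butyldimethylsilyl ether; the buffered acid should leave the tertiary alcohol and the alkene alone.

Step 14
Reactants: 25 4-hydroxybenzoic acid
Product: 27 4-{[tert-butyl(dimethyl)silyl]oxy}benzoic acid, via silyl ester 26 (not isolated)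
Conditions: tBuMe2SiCl (2.2 equiv), imidazole, DMF, rt; then K2CO3 (cat.), MeOH/THF/H2O; 1 M HCl to pH 4
Reagents that add atoms: tert-butyldimethylsilyl chloride (CC(C)(C)[Si](C)(C)Cl)
Why: Exhaustive silylation of phenol and acid, then selective hydrolysis of the silyl ester, gives the phenol-protected acid.

Step 15
Reactants: 24 diol; 27 4-{[tert-butyl(dimethyl)silyl]oxy}benzoic acid
Product: 29 (1R,3R,3aR,8S,8aS)-3-{[tert-butyl(dimethyl)silyl]oxy}-1-hydroxy-3a,6-dimethyl-1-(propan-2-yl)-1,2,3,3a,4,7,8,8a-octahydroazulen-8-yl 4-{[tert-butyl(dimethyl)silyl]oxy}benzoate, via mixed anhydride 28 (not isolated)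
Conditions: 2,4,6-trichlorobenzoyl chloride, Et3N, THF, rt; then 24, 4-(dimethylamino)pyridine, toluene, 40 °C
Reagents that add atoms: none
Why: Yamaguchi esterification through the mixed anhydride acylates the secondary C9 hydroxyl; the tertiary C7 hydroxyl does not react, and C9 keeps its configuration because its C–O bond is not broken.

Step 16
Reactants: 29 bis-silyl ester
Product: 30 (1R,3R,3aR,8S,8aS)-1,3-dihydroxy-3a,6-dimethyl-1-(propan-2-yl)-1,2,3,3a,4,7,8,8a-octahydroazulen-8-yl 4-hydroxybenzoate (skeleton 4R,5R,7R,8S,9S; CNP0215209.2)
Conditions: HF·pyridine, pyridine, THF, 0 °C to rt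
Reagents that add atoms: none
Why: Fluoride-driven cleavage of the aryl and the alkyl silyl ether under buffered, non-basic conditions that should spare the ester, the tertiary alcohol and the alkene.

## Compound list

1 | glyoxylic acid | O=CC(=O)O | starting material
2 | pent-4-enal | C=CCCC=O | starting material
3 | 5-hydroxy-4-(prop-2-en-1-yl)furan-2(5H)-one (racemic) | C=CCC1=CC(=O)OC1O | intermediate
4 | menthol (one enantiomer; the structures do not show its hand, here or in the menthyl groups) | CC(C)C1CCC(C)CC1O | starting material
5 | (5S)-5-menthyloxy-4-(prop-2-en-1-yl)furan-2(5H)-one | CC(C)C1CCC(C)CC1O[C@H]1OC(=O)C=C1CC=C | intermediate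
6 | trimethylsilyl ketene acetal of 7, {[(4R,5S)-4-methyl-5-menthyloxy-4-(prop-2-en-1-yl)-4,5-dihydrofuran-2-yl]oxy}trimethylsilane | CC(C)C1CCC(C)CC1O[C@H]1OC(O[Si](C)(C)C)=C[C@@]1(C)CC=C | intermediate (not isolated)
7 | (4R,5S)-4-methyl-5-menthyloxy-4-(prop-2-en-1-yl)dihydrofuran-2(3H)-one | CC(C)C1CCC(C)CC1O[C@H]1OC(=O)C[C@@]1(C)CC=C | intermediate
8 | 3-methylbut-3-en-1-ol | C=C(C)CCO | starting material
9 | 3-methylbut-3-enal | C=C(C)CC=O | intermediate
10 | lithium enolate of 7 | CC(C)C1CCC(C)CC1O[C@H]1OC(O[Li])=C[C@@]1(C)CC=C | intermediate (not isolated)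
11 | (3S,4R,5S)-3-[(1S)-1-hydroxy-3-methylbut-3-en-1-yl]-4-methyl-5-menthyloxy-4-(prop-2-en-1-yl)dihydrofuran-2(3H)-one | CC(C)C1CCC(C)CC1O[C@H]1OC(=O)[C@H]([C@@H](O)CC(C)=C)[C@@]1(C)CC=C | intermediate
12 | (3S,3aR,8S,8aS)-8-hydroxy-3a,6-dimethyl-3-menthyloxy-3,3a,4,7,8,8a-hexahydro-1H-cyclohepta[c]furan-1-one | CC(C)C1CCC(C)CC1O[C@H]1OC(=O)[C@@H]2[C@@H](O)CC(C)=CC[C@@]12C | intermediate
13 | (1S,2R,7S)-2-formyl-7-hydroxy-2,5-dimethylcyclohept-4-ene-1-carboxylic acid (formed as its potassium salt) | CC1=CC[C@@](C)(C=O)[C@H](C(=O)O)[C@@H](O)C1 | intermediate (not isolated)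
14 | (1S,2R,7S)-7-hydroxy-2-(hydroxymethyl)-2,5-dimethylcyclohept-4-ene-1-carboxylic acid (formed as its potassium salt) | CC1=CC[C@@](C)(CO)[C@H](C(=O)O)[C@@H](O)C1 | intermediate (not isolated)
15 | (3aR,8S,8aS)-8-hydroxy-3a,6-dimethyl-3,3a,4,7,8,8a-hexahydro-1H-cyclohepta[c]furan-1-one | CC1=CC[C@@]2(C)COC(=O)[C@@H]2[C@@H](O)C1 | intermediate
16 | (3aR,8S,8aS)-3a,6-dimethyl-8-[(triethylsilyl)oxy]-3,3a,4,7,8,8a-hexahydro-1H-cyclohepta[c]furan-1-one | CC1=CC[C@@]2(C)COC(=O)[C@@H]2[C@@H](O[Si](CC)(CC)CC)C1 | intermediate
17 | (1S,2R,7S)-2-(hydroxymethyl)-2,5-dimethyl-7-[(triethylsilyl)oxy]cyclohept-4-ene-1-carboxylic acid (formed as its lithium salt) | CC1=CC[C@@](C)(CO)[C@H](C(=O)O)[C@@H](O[Si](CC)(CC)CC)C1 | intermediate (not isolated)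
18 | tert-butyldimethylsilyl (1S,2R,7S)-2-({[tert-butyl(dimethyl)silyl]oxy}methyl)-2,5-dimethyl-7-[(triethylsilyl)oxy]cyclohept-4-ene-1-carboxylate | CC1=CC[C@@](C)(CO[Si](C)(C)C(C)(C)C)[C@H](C(=O)O[Si](C)(C)C(C)(C)C)[C@@H](O[Si](CC)(CC)CC)C1 | intermediate (not isolated)
19 | (1S,2R,7S)-2-({[tert-butyl(dimethyl)silyl]oxy}methyl)-2,5-dimethyl-7-[(triethylsilyl)oxy]cyclohept-4-ene-1-carboxylic acid | CC1=CC[C@@](C)(CO[Si](C)(C)C(C)(C)C)[C@H](C(=O)O)[C@@H](O[Si](CC)(CC)CC)C1 | intermediate
20 | (1S,2R,7S)-2-({[tert-butyl(dimethyl)silyl]oxy}methyl)-2,5-dimethyl-7-[(triethylsilyl)oxy]cyclohept-4-ene-1-carbonyl chloride | CC1=CC[C@@](C)(CO[Si](C)(C)C(C)(C)C)[C@H](C(=O)Cl)[C@@H](O[Si](CC)(CC)CC)C1 | intermediate (not isolated)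
21 | 2-diazo-1-[(1S,2R,7S)-2-({[tert-butyl(dimethyl)silyl]oxy}methyl)-2,5-dimethyl-7-[(triethylsilyl)oxy]cyclohept-4-en-1-yl]ethan-1-one | CC1=CC[C@@](C)(CO[Si](C)(C)C(C)(C)C)[C@H](C(=O)C=[N+]=[N-])[C@@H](O[Si](CC)(CC)CC)C1 | intermediate
22 | (3R,3aR,8S,8aS)-3-{[tert-butyl(dimethyl)silyl]oxy}-3a,6-dimethyl-8-[(triethylsilyl)oxy]-3,3a,4,7,8,8a-hexahydroazulen-1(2H)-one | CC1=CC[C@@]2(C)[C@H](O[Si](C)(C)C(C)(C)C)CC(=O)[C@@H]2[C@@H](O[Si](CC)(CC)CC)C1 | intermediate
23 | (1R,3R,3aR,8S,8aS)-3-{[tert-butyl(dimethyl)silyl]oxy}-3a,6-dimethyl-1-(propan-2-yl)-8-[(triethylsilyl)oxy]-1,2,3,3a,4,7,8,8a-octahydroazulen-1-ol | CC1=CC[C@@]2(C)[C@H](O[Si](C)(C)C(C)(C)C)C[C@@](O)(C(C)C)[C@@H]2[C@@H](O[Si](CC)(CC)CC)C1 | intermediate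
24 | (1R,3R,3aR,8S,8aS)-3-{[tert-butyl(dimethyl)silyl]oxy}-3a,6-dimethyl-1-(propan-2-yl)-1,2,3,3a,4,7,8,8a-octahydroazulene-1,8-diol | CC1=CC[C@@]2(C)[C@H](O[Si](C)(C)C(C)(C)C)C[C@@](O)(C(C)C)[C@@H]2[C@@H](O)C1 | intermediate
25 | 4-hydroxybenzoic acid | O=C(O)c1ccc(O)cc1 | starting material
26 | tert-butyldimethylsilyl 4-{[tert-butyl(dimethyl)silyl]oxy}benzoate | CC(C)(C)[Si](C)(C)Oc1ccc(cc1)C(=O)O[Si](C)(C)C(C)(C)C | intermediate (not isolated)
27 | 4-{[tert-butyl(dimethyl)silyl]oxy}benzoic acid | CC(C)(C)[Si](C)(C)Oc1ccc(cc1)C(=O)O | intermediate
28 | 4-{[tert-butyl(dimethyl)silyl]oxy}benzoic 2,4,6-trichlorobenzoic anhydride | CC(C)(C)[Si](C)(C)Oc1ccc(cc1)C(=O)OC(=O)c1c(Cl)cc(Cl)cc1Cl | intermediate (not isolated)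
29 | (1R,3R,3aR,8S,8aS)-3-{[tert-butyl(dimethyl)silyl]oxy}-1-hydroxy-3a,6-dimethyl-1-(propan-2-yl)-1,2,3,3a,4,7,8,8a-octahydroazulen-8-yl 4-{[tert-butyl(dimethyl)silyl]oxy}benzoate | CC1=CC[C@@]2(C)[C@H](O[Si](C)(C)C(C)(C)C)C[C@@](O)(C(C)C)[C@@H]2[C@@H](OC(=O)c2ccc(O[Si](C)(C)C(C)(C)C)cc2)C1 | intermediate
30 | (1R,3R,3aR,8S,8aS)-1,3-dihydroxy-3a,6-dimethyl-1-(propan-2-yl)-1,2,3,3a,4,7,8,8a-octahydroazulen-8-yl 4-hydroxybenzoate | CC1=CC[C@@]2(C)[C@H](O)C[C@@](O)(C(C)C)[C@@H]2[C@@H](OC(=O)c2ccc(O)cc2)C1 | target

## Step count and least certain steps

Total: 16 steps. Longest linear sequence: 14 steps (steps 1, 2, 3, 5–13, 15, 16). Steps 4 and 14 prepare the two side components.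

**Step 11 (key step).** The carbenoid may be drawn off into transannular cyclopropanation of C1=C2, insertion at the allylic C3–H or C10–H bonds, silyl transfer through an oxonium ylide at the C9 oxygen, or insertion into the other C5 hydrogen. All of these start from the same reactive intermediate, and only conformational and electronic bias separate them.
Fallback: close C5–C6 by an intramolecular aldol addition instead. It sets out from 16 and returns at 22. One equivalent of MeLi in THF at −78 °C should open the lactone 16 to the hydroxy methyl ketone F1, in equilibrium with its hemiketal. Dess–Martin oxidation should then give the keto aldehyde F2, whose aldehyde cannot enolise. LiN(SiMe3)2 at −78 °C should form the kinetic methyl enolate, which adds to the aldehyde to give the β-hydroxy cyclopentanone F3; the C5 configuration then depends on the chelated aldol transition state and may require separation. tBuMe2SiOTf/2,6-lutidine should convert this alcohol into 22.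

**Step 5.** Simple diastereoselection at C9 may be poor for a lithium or zinc lactone enolate beside a quaternary carbon. The β,γ-unsaturated aldehyde may be lost by enolisation or by isomerisation to the conjugated enal.
Fallback: a Lewis-acid aldol with reagent control of the aldehyde face. It sets out from 6 (obtained from 5 by non-aqueous work-up of step 3) and returns at 11. The silyl ketene acetal 6 and 9 are combined at −78 °C in the presence of the oxazaborolidinone made from N-tosylvaline and BH3·THF, the valine enantiomer being chosen to match the 9S carbinol. The enolate face is still set by the substrate. No new compound is made on this way (F0).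

**Step 3.** Methyl transfer to the β,β-disubstituted acceptor may be slow, with reduction or 1,2-addition taking over.
Fallback: reverse the order of the two C4 substituents. It sets out from 4 and returns at 7. 5-Hydroxy-4-methylfuran-2(5H)-one F4, a commercial compound, is acetalised with 4 (whichever enantiomer leads to 7) as in step 2, and the 5R menthyl acetal F5 is collected. The allylcopper reagent from allylMgBr, CuBr·SMe2 and Me3SiCl should add anti to the menthyloxy group to give the allyl lactone F6, which has the same 4R quaternary centre as 7 but the opposite acetal configuration. 10-Camphorsulfonic acid in toluene then equilibrates the acetal carbon, and 7 is separated.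

**Step 10.** The acid chloride 20 may cyclise onto the C5 silyl ether with loss of the silyl chloride, or form a ketene and epimerise C8.
Fallback: build the diazo ketone by diazo transfer instead of acylation. It sets out from 19 and returns at 21. EDC·HCl, HOBt and MeNHOMe·HCl should give the Weinreb amide F7, and MeMgBr should convert it into the methyl ketone F8. LiN(SiMe3)2 and CF3CO2CH2CF3 at −78 °C should give the trifluoroacetylated ketone F9. MsN3, Et3N and water in MeCN should then transfer the diazo group with loss of the trifluoroacetyl group, giving 21.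

**Step 12.** The branched reagent may reduce the ketone by β-hydride transfer, or enolise it with loss of a silanolate. Attack from the methyl face cannot be excluded.
Fallback: add an sp2 nucleophile and reduce afterwards. It sets out from 22 and returns at 23. IsopropenylMgBr/CeCl3 at −78 °C should give the isopropenyl carbinol F10. H2 with RhCl(PPh3)3 (monovalent rhodium) in benzene should hydrogenate the 1,1-disubstituted alkene and leave the trisubstituted ring alkene, giving 23.

## Further compounds

F1 | step 11 | 1-[(1S,2R,7S)-2-(hydroxymethyl)-2,5-dimethyl-7-[(triethylsilyl)oxy]cyclohept-4-en-1-yl]ethan-1-one | CC1=CC[C@@](C)(CO)[C@H](C(C)=O)[C@@H](O[Si](CC)(CC)CC)C1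
F2 | step 11 | (1R,2S,3S)-2-acetyl-1,5-dimethyl-3-[(triethylsilyl)oxy]cyclohept-5-ene-1-carbaldehyde | CC1=CC[C@@](C)(C=O)[C@H](C(C)=O)[C@@H](O[Si](CC)(CC)CC)C1
F3 | step 11 | (3R,3aR,8S,8aS)-3-hydroxy-3a,6-dimethyl-8-[(triethylsilyl)oxy]-3,3a,4,7,8,8a-hexahydroazulen-1(2H)-one | CC1=CC[C@@]2(C)[C@H](O)CC(=O)[C@@H]2[C@@H](O[Si](CC)(CC)CC)C1
F0 | step 5 | none | none
F4 | step 3 | 5-hydroxy-4-methylfuran-2(5H)-one | CC1=CC(=O)OC1O
F5 | step 3 | (5R)-4-methyl-5-menthyloxyfuran-2(5H)-one | CC(C)C1CCC(C)CC1O[C@@H]1OC(=O)C=C1C
F6 | step 3 | (4R,5R)-4-methyl-5-menthyloxy-4-(prop-2-en-1-yl)dihydrofuran-2(3H)-one | CC(C)C1CCC(C)CC1O[C@@H]1OC(=O)C[C@@]1(C)CC=C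
F7 | step 10 | (1S,2R,7S)-2-({[tert-butyl(dimethyl)silyl]oxy}methyl)-N-methoxy-N,2,5-trimethyl-7-[(triethylsilyl)oxy]cyclohept-4-ene-1-carboxamide | CC1=CC[C@@](C)(CO[Si](C)(C)C(C)(C)C)[C@H](C(=O)N(C)OC)[C@@H](O[Si](CC)(CC)CC)C1
F8 | step 10 | 1-[(1S,2R,7S)-2-({[tert-butyl(dimethyl)silyl]oxy}methyl)-2,5-dimethyl-7-[(triethylsilyl)oxy]cyclohept-4-en-1-yl]ethan-1-one | CC1=CC[C@@](C)(CO[Si](C)(C)C(C)(C)C)[C@H](C(C)=O)[C@@H](O[Si](CC)(CC)CC)C1
F9 | step 10 | 1-[(1S,2R,7S)-2-({[tert-butyl(dimethyl)silyl]oxy}methyl)-2,5-dimethyl-7-[(triethylsilyl)oxy]cyclohept-4-en-1-yl]-4,4,4-trifluorobutane-1,3-dione | CC1=CC[C@@](C)(CO[Si](C)(C)C(C)(C)C)[C@H](C(=O)CC(=O)C(F)(F)F)[C@@H](O[Si](CC)(CC)CC)C1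
F10 | step 12 | (1S,3R,3aR,8S,8aS)-3-{[tert-butyl(dimethyl)silyl]oxy}-3a,6-dimethyl-1-(prop-1-en-2-yl)-8-[(triethylsilyl)oxy]-1,2,3,3a,4,7,8,8a-octahydroazulen-1-ol | CC1=CC[C@@]2(C)[C@H](O[Si](C)(C)C(C)(C)C)C[C@@](O)(C(C)=C)[C@@H]2[C@@H](O[Si](CC)(CC)CC)C1
A1 | alternative 1 | 8a-methyl azulenone with C9 methyl enol ether, C5 ketone and C7 silyl ether | CC=1C=C[C@@]2(C)C(=O)C[C@@](O[Si](C)(C)C(C)(C)C)(C(C)C)C2=C(OC)C=1
A2 | alternative 2 | bicyclic C9 silyl enol ether with the C1(Me)=C2 alkene in place | CC1=CC[C@@]2(C)[C@H](O[Si](C)(C)C(C)(C)C)C[C@@](O[Si](CC)(CC)CC)(C(C)C)C2=C(O[Si](C)(C)C(C)(C)C)C1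
A3 | alternative 2 | propyne | CC#C
A4 | alternative 3 | target with the phenol as its tert-butyldimethylsilyl ether | CC1=CC[C@@]2(C)[C@H](O)C[C@@](O)(C(C)C)[C@@H]2[C@@H](OC(=O)c2ccc(O[Si](C)(C)C(C)(C)C)cc2)C1
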